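The substrate left at the end is the reading to watch. In Tuesday's run it stops near 1.05% and in Thursday's run near 1.15%, not at zero, although by my count reagent remains.

| setting | Tuesday's | Thursday's | flask |
|---|---|---|---|
| substrate | 0.050 M | 0.075 M | 0.10 M |
| reagent | 0.12 M | 0.12 M | 0.120 M |
| catalyst | 1 mM | 1 mM | 1.0 mM |
| remark | run made earlier | run made earlier |  |
| time |  |  | 20 h |

| run | time / h | isomer of the product / % | side product / % | target / % | substrate / % |
|---|---|---|---|---|---|
| Tuesday's | 3.00 | 81.8 | 2.3 | 5.2 | 10.0 |
| Tuesday's | 6.00 | 93.5 | 2.4 | 0.8 | 2.4 |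
| Tuesday's | 10.0 | 95.2 | 2.7 | 0.5 | 0.7 |
| Tuesday's | 12.0 | 95.7 | 2.8 | 0 | 1.4 |
| Tuesday's | 15.0 | 95.7 | 1.8 | 0.5 | 0.8 |
| Tuesday's | 20.0 | 95.2 | 2.6 | 0.5 | 1.3 |
| Thursday's | 1.50 | 57.5 | 2.9 | 12.9 | 25.7 |
| Thursday's | 2.50 | 72.7 | 3.2 | 7.7 | 16.2 |
| Thursday's | 4.00 | 83.9 | 3.9 | 3.2 | 8.2 |
| Thursday's | 8.00 | 91.7 | 4.2 | 0.5 | 2.3 |
| Thursday's | 12.0 | 93.4 | 4.2 | 0.5 | 0.8 |
| Thursday's | 20.0 | 93.3 | 4.2 | 0.1 | 1.5 |

(each reading ± 0.3 percentage points)

1. where most of what was charged as substrate, at 20 h is found (substrate / isomer of the product / side product / target)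
2. the largest share itself, whichever of these holds it, in percent of the substrate charged

- in percentages every species weighs as the substrate in it: one side product counts as two

1. I assume that each isomer of the product and each side product holds one reagent. The plateau quotient (an equilibrium quotient) c(isomer)/(c(substrate)·c(reagent)), which I call Q, then reads 1260 L mol⁻¹ on Tuesday and 1670 L mol⁻¹ on Thursday, so I use 1470 L mol⁻¹. Each of these substrate readings carries a scatter of 0.3 percentage points, so this is a rough reading. The share of substrate left is then the isomer share divided by Q·c(reagent).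

2. Side product grows about in step with the substrate charge in these runs, which gives 5.40% in this flask.

3. I add Thursday's unaccounted 0.900% and 0.5% of target. With no substrate left, the isomer would hold 93.2%, leaving c(reagent) = 0.0241 M.

4. The weak link is that zero substrate. The rule gives 2.63%, so the isomer falls to 90.6% and c(reagent) rises to 0.0267 M. A second pass gives 2.31% substrate and 90.9% isomer.

5. Thursday's early decay reads as 8.00 L mol⁻¹ h⁻¹. At that c(reagent) the substrate half-life is 3.24 h, short against 20 h, so I expect this flask to reach its plateau.

The forecast names isomer of the product at 90%, expecting “about 1–3% substrate at 20 h”, and my 90.9% stands above it.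

The flask at 20 h gives isomer of the product with 90.2%, and substrate 2.18%.

    substrate + reagent ⇌ target (K = 7.10 L mol⁻¹, k = 92.0 L mol⁻¹ h⁻¹)
    substrate + reagent ⇌ isomer of the product (K = 1600 L mol⁻¹, k = 12.0 L mol⁻¹ h⁻¹)
    target + catalyst ⇌ isomer of the product + catalyst, rate k3*[catalyst]*[target] forward; the back reaction follows from the equilibrium constant (k = 7.10 L mol⁻¹ h⁻¹)
    2 substrate → homo dimer (k = 0.200 L mol⁻¹ h⁻¹)
    substrate + target → side product (k = 1.50 L mol⁻¹ h⁻¹)

The relaxation half-life between substrate + reagent and isomer of the product, by this step alone and both ways together, is 1.96 h at 20.0 h, short against 20 h. With the 22.2% of its reagent charge left in this flask, Q gives 2.31% substrate beside the 2.18% found. In the neighbouring flask with 0.17 M of substrate, reagent is first to run out, with 1.9% of its charge left, and Q gives 19.5% substrate beside the 17% found.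

The readings were generated by integration for substances that don't exist; scatter was added.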